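**Retrosynthetic overview**
- The target comes from its penta-silyl ether by fluoride. The C3–aryl bond is cut back to a C3 carboxylic acid (redox-active ester, nickel decarboxylative arylation, aryl delivered trans to the C2 aryl group), and the C5–vinyl bond is cut by a Heck disconnection to a 5-bromo dihydrobenzofuran-3-carboxylate.
- Structural feature used: O1, C2 with its 4-oxygenated phenyl ring, C3 and the benzo ring (C3a–C7a) are a (2S)-flavanone minus its carbonyl carbon. Moving the benzo carbon from the carbonyl carbon to C3 makes C3–C3a, contracts the pyranone to the dihydrofuran and turns the old carbonyl carbon into CO2Me.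
- The flavanone comes from 6-bromochromone and (4-hydroxyphenyl)boronic acid by enantioselective conjugate addition (sets C2), then pivaloylation.
- Ring order: the benzo ring and pyranone are bought; the dihydrofuran ring forms by the six-to-five contraction; both resorcinol rings are attached intact.
- Protecting groups: pivalate through the key step; the stilbene methyl ethers are removed at the robust ester stage and all phenols are carried as silyl ethers, so the last step is a fluoride desilylation.

Key step: step 3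

Assumption: the sense of induction of the pyridine-oxazoline catalyst with chromones is taken to parallel that with carbocyclic enones, so the (R)-tert-butyl ligand is written for the (2S)-flavanone; the antipodal ligand is equally available should the sense be opposite.

**Step 1**
Reactants: 1 6-bromochromone; 2 (4-hydroxyphenyl)boronic acid
Product: 3 (2S)-6-bromo-2-(4-hydroxyphenyl)chroman-4-one
Conditions: Pd(OCOCF3)2 (5 mol%), (R)-4-tert-butyl-2-(pyridin-2-yl)-4,5-dihydrooxazole [(R)-t-BuPyOx, 6 mol%], NH4PF6 (30 mol%), H2O (5 equiv), ClCH2CH2Cl, 60 °C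
Reagents that add atoms: none
Why: Palladium-catalysed asymmetric conjugate addition of an arylboronic acid to a chromone: transmetalation to the cationic divalent palladium–pyridine-oxazoline complex, enantioface-selective insertion of the C2=C3 bond under control of the tert-butyl oxazoline (this sets C2) and protonolysis of the palladium enolate should give the (2S)-flavanone; the aryl bromide is inert because no zerovalent palladium–phosphine species is present.

**Step 2**
Reactants: 3 (2S)-6-bromo-2-(4-hydroxyphenyl)chroman-4-one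
Product: 4 4-[(2S)-6-bromo-4-oxo-3,4-dihydro-2H-chromen-2-yl]phenyl 2,2-dimethylpropanoate [(2S)-6-bromo-2-[4-(pivaloyloxy)phenyl]chroman-4-one]
Conditions: PivCl, pyridine, DMAP (cat.), CH2Cl2, 0 °C
Reagents that add atoms: pivaloyl chloride, CC(C)(C)C(Cl)=O
Why: Acylation of the phenol with nucleophilic catalysis; the weak base and low temperature avoid retro-oxa-Michael opening that would racemise C2, and the hindered, electron-withdrawing pivalate should survive the acid of step 3 and make the C2 aryl ring electron-poor.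

**Step 3**
Reactants: 4 (2S)-6-bromo-2-[4-(pivaloyloxy)phenyl]chroman-4-one
Product: 7 methyl (2S,3S)-5-bromo-2-[4-(pivaloyloxy)phenyl]-2,3-dihydro-1-benzofuran-3-carboxylate (2,3-trans), via methyl enol ether 5 (not isolated), via 3-iodanyl dimethyl ketal 6 (not isolated)
Conditions: PhI(OAc)2 (1.3 equiv), conc. H2SO4 (0.5 equiv), HC(OMe)3, 0 °C to rt
Reagents that add atoms: trimethyl orthoformate, COC(OC)OC
Why: Acid and HC(OMe)3 turn the ketone into its ketal and methyl enol ether 5, which attacks the trivalent iodine electrophile at C3 on the face anti to the C2 aryl group while methanol caps C4 to give 6; PhI then leaves as the benzo carbon C4a shifts from C4 to C3 with inversion through a phenonium-like bridged transition state, and the dimethoxycarbenium ion loses one methyl group to acetate to give the ester. The closest known reaction type is the oxidative ring contraction of flavanones (1,2-aryl shift of aryl ketone ketals) with trivalent iodine or trivalent thallium reagents in trimethyl orthoformate. The five-membered ring closes by ring contraction, not chain cyclisation: C4a bridges C4 and C3 in a three-membered, 3-exo-tet-like displacement at C3 and the C4–C4a bond breaks, leaving O1–C2–C3–C3a–C7a. The new stereocentre C3 is controlled by C2 through anti addition of iodine followed by invertive migration, which places CO2Me trans to the C2 aryl group (also the thermodynamic epimer); C2 itself is not touched. The step needs migration of the benzo ring in preference to the C2 aryl group (isoflavone) and to elimination (flavone): the pivaloyloxyphenyl ring is a poor migrating group and a poor stabiliser of charge at C2, the two ketal oxygens push the C4-to-C3 shift, and the ring oxygen ortho to C4a raises the migratory aptitude of the benzo ring.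

**Step 4**
Reactants: 7 methyl (2S,3S)-5-bromo-2-[4-(pivaloyloxy)phenyl]-2,3-dihydro-1-benzofuran-3-carboxylate; 8 3,5-dimethoxystyrene
Product: 9 methyl (2S,3S)-5-[(E)-2-(3,5-dimethoxyphenyl)ethenyl]-2-[4-(pivaloyloxy)phenyl]-2,3-dihydro-1-benzofuran-3-carboxylate
Conditions: Pd(OAc)2 (5 mol%), P(o-tol)3 (10 mol%), Et3N, DMF, 100 °C
Reagents that add atoms: none
Why: Mizoroki–Heck reaction: oxidative addition of zerovalent palladium into the C5–Br bond, syn insertion of the styrene at its terminal carbon and syn β-hydride elimination should give the E stilbene; ester and pivalate tolerate the amine base, and any epimerisation at C3 returns to the favoured trans ester and is irrelevant after step 10.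

**Step 5**
Reactants: 9 methyl (2S,3S)-5-[(E)-2-(3,5-dimethoxyphenyl)ethenyl]-2-[4-(pivaloyloxy)phenyl]-2,3-dihydro-1-benzofuran-3-carboxylate
Product: 10 methyl (2S,3S)-5-[(E)-2-(3,5-dihydroxyphenyl)ethenyl]-2-[4-(pivaloyloxy)phenyl]-2,3-dihydro-1-benzofuran-3-carboxylate
Conditions: BBr3 (6 equiv), CH2Cl2, −78 to 0 °C; then H2O
Reagents that add atoms: none
Why: Lewis-acid cleavage of aryl methyl ethers: BBr3 binds the methoxy oxygens and bromide removes the methyl groups by SN2; at or below 0 °C the methyl ester and hindered pivalate should be kept (any ester cleavage converges in step 6), and ionisation of the ring C2–O1 bond is disfavoured here by the electron-poor pivaloyloxyphenyl ring and the C3 ester.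

**Step 6**
Reactants: 10 methyl (2S,3S)-5-[(E)-2-(3,5-dihydroxyphenyl)ethenyl]-2-[4-(pivaloyloxy)phenyl]-2,3-dihydro-1-benzofuran-3-carboxylate
Product: 11 (2S,3S)-5-[(E)-2-(3,5-dihydroxyphenyl)ethenyl]-2-(4-hydroxyphenyl)-2,3-dihydro-1-benzofuran-3-carboxylic acid
Conditions: LiOH·H2O, degassed THF/MeOH/H2O, 0 °C to rt; then aq. HCl to pH 3
Reagents that add atoms: lithium hydroxide, [Li+].[OH-]
Why: Saponification (acyl–oxygen cleavage by hydroxide) of the methyl ester and the aryl pivalate; ring opening by β-elimination of the aryloxide from the C3 enolate would be the reverse of a disfavoured 5-endo-trig closure, and epimerisation at C3 is harmless because trans is favoured and C3 is re-set in step 10.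

**Step 7**
Reactants: 11 (2S,3S)-5-[(E)-2-(3,5-dihydroxyphenyl)ethenyl]-2-(4-hydroxyphenyl)-2,3-dihydro-1-benzofuran-3-carboxylic acid
Product: 13 (2S,3S)-2-[4-(tert-butyldimethylsilyloxy)phenyl]-5-[(E)-2-[3,5-bis(tert-butyldimethylsilyloxy)phenyl]ethenyl]-2,3-dihydro-1-benzofuran-3-carboxylic acid, via fourfold silylated silyl ester 12 (not isolated)
Conditions: TBSCl (6 equiv), imidazole, DMF, rt; then AcOH/THF/H2O, rt
Reagents that add atoms: tert-butyldimethylsilyl chloride, CC(C)(C)[Si](C)(C)Cl
Why: Silylation of the three phenols and the acid with TBSCl/imidazole; the silyl ester is far more labile than the aryl silyl ethers and is cleaved selectively by the dilute acetic acid work-up.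

**Step 8**
Reactants: 13 (2S,3S)-2-[4-(tert-butyldimethylsilyloxy)phenyl]-5-[(E)-2-[3,5-bis(tert-butyldimethylsilyloxy)phenyl]ethenyl]-2,3-dihydro-1-benzofuran-3-carboxylic acid
Product: 14 1,3-dioxoisoindolin-2-yl (2S,3S)-2-[4-(tert-butyldimethylsilyloxy)phenyl]-5-[(E)-2-[3,5-bis(tert-butyldimethylsilyloxy)phenyl]ethenyl]-2,3-dihydro-1-benzofuran-3-carboxylate
Conditions: N-hydroxyphthalimide, N,N'-diisopropylcarbodiimide, DMAP (cat.), CH2Cl2, rt
Reagents that add atoms: N-hydroxyphthalimide, O=C1c2ccccc2C(=O)N1O
Why: Carbodiimide-mediated (Steglich-type) esterification gives the redox-active ester under neutral conditions that leave the aryl silyl ethers and the stilbene untouched.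

**Step 9**
Reactants: 15 5-bromobenzene-1,3-diol
Product: 16 1-bromo-3,5-bis(tert-butyldimethylsilyloxy)benzene
Conditions: TBSCl (2.4 equiv), imidazole, DMF, rt
Reagents that add atoms: tert-butyldimethylsilyl chloride, CC(C)(C)[Si](C)(C)Cl
Why: Standard silylation of phenols; the silyl ethers tolerate magnesium insertion and the organozinc reagent and are removed by fluoride at the end.

**Step 10**
Reactants: 14 1,3-dioxoisoindolin-2-yl ester of acid 13; 16 1-bromo-3,5-bis(tert-butyldimethylsilyloxy)benzene
Product: 19 penta-O-(tert-butyldimethylsilyl)-(2S,3S)-trans-δ-viniferin, via arylmagnesium bromide 17 (not isolated), via arylzinc chloride 18 (not isolated)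
Conditions: 16, Mg, LiCl, THF, rt; ZnCl2, THF, 0 °C to rt; then 14, NiCl2(dme) (20 mol%), 4,4'-di-tert-butyl-2,2'-bipyridine (40 mol%), THF/DMF, rt
Reagents that add atoms: none
Why: Nickel-catalysed decarboxylative Negishi-type arylation of a redox-active ester: single-electron reduction of the phthalimide ester by low-valent nickel releases CO2 and phthalimide and leaves the planar benzylic C3 radical, which is captured by the aryl–nickel species on the face away from the C2 aryl group, so reductive elimination should form the C3–aryl bond trans to it and set C3 (3S) under control of C2; the stilbene and silyl ethers are inert, and the bromine that would interfere was consumed in step 4.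

**Step 11**
Reactants: 19 penta-O-(tert-butyldimethylsilyl)-(2S,3S)-trans-δ-viniferin
Product: 20 (2S,3S)-trans-δ-viniferin
Conditions: TBAF (6 equiv), AcOH (6 equiv), THF, 0 °C
Reagents that add atoms: none
Why: Fluoride-mediated cleavage of the five aryl silyl ethers, driven by the Si–F bond; the acetic acid buffer keeps the phenols protonated, so neither quinone-methide opening of the C2–O1 bond nor phenolate oxidation should occur, and neither stereocentre nor the E alkene is touched.

**Compound list**
1 | 6-bromochromone (6-bromo-4H-chromen-4-one) | O=c1ccoc2ccc(Br)cc12 | starting material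
2 | (4-hydroxyphenyl)boronic acid | OB(O)c1ccc(O)cc1 | starting material
3 | (2S)-6-bromo-2-(4-hydroxyphenyl)chroman-4-one | Oc1ccc([C@@H]2CC(=O)c3cc(Br)ccc3O2)cc1 | intermediate
4 | (2S)-6-bromo-2-[4-(pivaloyloxy)phenyl]chroman-4-one | CC(C)(C)C(=O)Oc1ccc([C@@H]2CC(=O)c3cc(Br)ccc3O2)cc1 | intermediate
5 | 4-[(2S)-6-bromo-4-methoxy-2H-chromen-2-yl]phenyl pivalate (methyl enol ether, not isolated) | CC(C)(C)C(=O)Oc1ccc([C@@H]2C=C(OC)c3cc(Br)ccc3O2)cc1 | intermediate
6 | 4-[2,3-trans-3-[acetoxy(phenyl)-λ3-iodanyl]-6-bromo-4,4-dimethoxychroman-2-yl]phenyl pivalate (iodine anti to the C2 aryl group, C2 as in 4; not isolated) | CC(C)(C)C(=O)Oc1ccc([C@@H]2[C@@H](I(OC(C)=O)c4ccccc4)C(OC)(OC)c3cc(Br)ccc3O2)cc1 | intermediate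
7 | methyl (2S,3S)-5-bromo-2-[4-(pivaloyloxy)phenyl]-2,3-dihydro-1-benzofuran-3-carboxylate (trans) | CC(C)(C)C(=O)Oc1ccc([C@H]2Oc3ccc(Br)cc3[C@@H]2C(=O)OC)cc1 | intermediate
8 | 3,5-dimethoxystyrene | C=Cc1cc(OC)cc(OC)c1 | starting material
9 | methyl (2S,3S)-5-[(E)-2-(3,5-dimethoxyphenyl)ethenyl]-2-[4-(pivaloyloxy)phenyl]-2,3-dihydro-1-benzofuran-3-carboxylate | CC(C)(C)C(=O)Oc1ccc([C@H]2Oc3ccc(/C=C/c4cc(OC)cc(OC)c4)cc3[C@@H]2C(=O)OC)cc1 | intermediate
10 | methyl (2S,3S)-5-[(E)-2-(3,5-dihydroxyphenyl)ethenyl]-2-[4-(pivaloyloxy)phenyl]-2,3-dihydro-1-benzofuran-3-carboxylate | CC(C)(C)C(=O)Oc1ccc([C@H]2Oc3ccc(/C=C/c4cc(O)cc(O)c4)cc3[C@@H]2C(=O)OC)cc1 | intermediate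
11 | (2S,3S)-5-[(E)-2-(3,5-dihydroxyphenyl)ethenyl]-2-(4-hydroxyphenyl)-2,3-dihydro-1-benzofuran-3-carboxylic acid | Oc1ccc([C@H]2Oc3ccc(/C=C/c4cc(O)cc(O)c4)cc3[C@@H]2C(=O)O)cc1 | intermediate
12 | tert-butyldimethylsilyl (2S,3S)-2-[4-(tert-butyldimethylsilyloxy)phenyl]-5-[(E)-2-[3,5-bis(tert-butyldimethylsilyloxy)phenyl]ethenyl]-2,3-dihydro-1-benzofuran-3-carboxylate (not isolated) | CC(C)(C)[Si](C)(C)Oc1ccc([C@H]2Oc3ccc(/C=C/c4cc(O[Si](C)(C)C(C)(C)C)cc(O[Si](C)(C)C(C)(C)C)c4)cc3[C@@H]2C(=O)O[Si](C)(C)C(C)(C)C)cc1 | intermediate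
13 | (2S,3S)-2-[4-(tert-butyldimethylsilyloxy)phenyl]-5-[(E)-2-[3,5-bis(tert-butyldimethylsilyloxy)phenyl]ethenyl]-2,3-dihydro-1-benzofuran-3-carboxylic acid | CC(C)(C)[Si](C)(C)Oc1ccc([C@H]2Oc3ccc(/C=C/c4cc(O[Si](C)(C)C(C)(C)C)cc(O[Si](C)(C)C(C)(C)C)c4)cc3[C@@H]2C(=O)O)cc1 | intermediate
14 | 1,3-dioxoisoindolin-2-yl (2S,3S)-2-[4-(tert-butyldimethylsilyloxy)phenyl]-5-[(E)-2-[3,5-bis(tert-butyldimethylsilyloxy)phenyl]ethenyl]-2,3-dihydro-1-benzofuran-3-carboxylate | CC(C)(C)[Si](C)(C)Oc1ccc([C@H]2Oc3ccc(/C=C/c4cc(O[Si](C)(C)C(C)(C)C)cc(O[Si](C)(C)C(C)(C)C)c4)cc3[C@@H]2C(=O)ON2C(=O)c3ccccc3C2=O)cc1 | intermediate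
15 | 5-bromobenzene-1,3-diol | Oc1cc(O)cc(Br)c1 | starting material
16 | 1-bromo-3,5-bis(tert-butyldimethylsilyloxy)benzene | CC(C)(C)[Si](C)(C)Oc1cc(Br)cc(O[Si](C)(C)C(C)(C)C)c1 | intermediate
17 | [3,5-bis(tert-butyldimethylsilyloxy)phenyl]magnesium bromide (not isolated) | CC(C)(C)[Si](C)(C)Oc1cc([Mg]Br)cc(O[Si](C)(C)C(C)(C)C)c1 | intermediate
18 | [3,5-bis(tert-butyldimethylsilyloxy)phenyl]zinc chloride (not isolated) | CC(C)(C)[Si](C)(C)Oc1cc([Zn]Cl)cc(O[Si](C)(C)C(C)(C)C)c1 | intermediate
19 | penta-O-(tert-butyldimethylsilyl)-(2S,3S)-trans-δ-viniferin | CC(C)(C)[Si](C)(C)Oc1ccc([C@H]2Oc3ccc(/C=C/c4cc(O[Si](C)(C)C(C)(C)C)cc(O[Si](C)(C)C(C)(C)C)c4)cc3[C@@H]2c2cc(O[Si](C)(C)C(C)(C)C)cc(O[Si](C)(C)C(C)(C)C)c2)cc1 | intermediate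
20 | (2S,3S)-trans-δ-viniferin, 5-[(E)-2-[(2S,3S)-3-(3,5-dihydroxyphenyl)-2-(4-hydroxyphenyl)-2,3-dihydro-1-benzofuran-5-yl]ethenyl]benzene-1,3-diol | Oc1ccc([C@H]2Oc3ccc(/C=C/c4cc(O)cc(O)c4)cc3[C@@H]2c2cc(O)cc(O)c2)cc1 | target

**Step count**
Total steps: 11. Longest linear sequence: 10 (steps 1–8, 10, 11); step 9 is a one-step side branch.

**Steps most likely to fail**

Step 3. The oxidation may be diverted into migration of the C2 aryl group (isoflavone formation), dehydrogenation to the flavone or α-methoxylation, in place of ring contraction. The fallback sets out from 4 and comes back at 7 by a Wolff ring contraction, which makes the same C3–C3a bond through a carbene and ketene. Deprotonation of 4 with LiN(SiMe3)2 in THF at −78 °C and trapping with 2,2,2-trifluoroethyl trifluoroacetate gives the 3-trifluoroacetyl flavanone F1. Deacylative diazo transfer (MsN3, Et3N, H2O, MeCN) gives the 3-diazoflavanone F2, whose C2 is unchanged in space but is named 2R because the diazo carbon outranks the aryl carbon. Irradiation at 365 nm in MeOH/THF expels N2, the benzo carbon migrates to C3 and methanol adds to the ketene, giving 7 together with its cis C3 epimer F3. DBU in toluene equilibrates F3 to the trans ester 7; the configuration at C3 is in any case erased in step 10.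

Step 10. The arylzinc reagent may consume the activated ester by acyl substitution or premature reduction before decarboxylative capture, or capture of the hindered C3 radical may be inefficient. The fallback sets out from 14 and 16 and comes back at 19 without an organometallic nucleophile. The Grignard reagent 17 made from 16 is quenched with iodine to give 1-iodo-3,5-bis(tert-butyldimethylsilyloxy)benzene F4. Ester 14 and F4 are then joined by a nickel-catalysed reductive cross-electrophile coupling (NiBr2(dme), 4,4'-di-tert-butyl-2,2'-bipyridine, Zn dust, DMA, rt), a known decarboxylative arylation of N-hydroxyphthalimide esters with aryl iodides. The same trans delivery to the C3 radical is expected.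

Step 5. Demethylation may be incomplete, or the Lewis acid may cleave the esters unevenly or open the benzylic C2–O1 ether. The fallback sets out from 7 and comes back at 11 without any Lewis acid. Commercial 3,5-dihydroxybenzaldehyde is silylated (TBSCl, imidazole, DMF) to 3,5-bis(tert-butyldimethylsilyloxy)benzaldehyde F5 and methylenated (Ph3PCH3Br, KOtBu, THF; Wittig reaction) to 3,5-bis(tert-butyldimethylsilyloxy)styrene F6. Heck coupling of 7 with F6 under the conditions of step 4 gives the silyl-protected stilbene ester F7. The LiOH treatment of step 6 then removes the methyl ester, the pivalate and both aryl silyl ethers in one operation to give 11.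

**Further compounds**
F1 | step 3 | 4-[(2S)-6-bromo-4-oxo-3-(trifluoroacetyl)-3,4-dihydro-2H-chromen-2-yl]phenyl pivalate (C3 epimers and enol form) | CC(C)(C)C(=O)Oc1ccc([C@@H]2C(C(=O)C(F)(F)F)C(=O)c3cc(Br)ccc3O2)cc1
F2 | step 3 | 4-[(2R)-6-bromo-3-diazo-4-oxo-3,4-dihydro-2H-chromen-2-yl]phenyl pivalate | CC(C)(C)C(=O)Oc1ccc([C@@H]2C(=[N+]=[N-])C(=O)c3cc(Br)ccc3O2)cc1
F3 | step 3 | methyl (2S,3R)-5-bromo-2-[4-(pivaloyloxy)phenyl]-2,3-dihydro-1-benzofuran-3-carboxylate (cis) | CC(C)(C)C(=O)Oc1ccc([C@H]2Oc3ccc(Br)cc3[C@H]2C(=O)OC)cc1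
F4 | step 10 | 1-iodo-3,5-bis(tert-butyldimethylsilyloxy)benzene | CC(C)(C)[Si](C)(C)Oc1cc(I)cc(O[Si](C)(C)C(C)(C)C)c1
F5 | step 5 | 3,5-bis(tert-butyldimethylsilyloxy)benzaldehyde | CC(C)(C)[Si](C)(C)Oc1cc(C=O)cc(O[Si](C)(C)C(C)(C)C)c1
F6 | step 5 | 3,5-bis(tert-butyldimethylsilyloxy)styrene | C=Cc1cc(O[Si](C)(C)C(C)(C)C)cc(O[Si](C)(C)C(C)(C)C)c1
F7 | step 5 | methyl (2S,3S)-5-[(E)-2-[3,5-bis(tert-butyldimethylsilyloxy)phenyl]ethenyl]-2-[4-(pivaloyloxy)phenyl]-2,3-dihydro-1-benzofuran-3-carboxylate | CC(C)(C)C(=O)Oc1ccc([C@H]2Oc3ccc(/C=C/c4cc(O[Si](C)(C)C(C)(C)C)cc(O[Si](C)(C)C(C)(C)C)c4)cc3[C@@H]2C(=O)OC)cc1
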